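**Retrosynthetic overview** (ring A = sulfated ring, ring B = central tribromo ring, ring C = terminal dibromophenoxy ring)

- Target ⇐ O-sulfation of the free phenol of ring A ⇐ cleavage of a mesylate that masks this phenol during bromination.
- The strategy rests on ring C: its only bromines sit on C2 and C4, ortho and para to its ether oxygen on C1, which is where a phenyl ether is brominated. Both C–Br bonds are therefore made last, with Br2/FeBr3 on a plain phenoxy ring, while ring A (two Br, OMs) and ring B (three Br, only C6–H free) are deactivated.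
- Ring A phenol oxygen ⇐ Baeyer–Villiger oxidation of a benzaldehyde; A–O–B ether ⇐ SNAr of 3,4,5-tribromo-2-phenoxyphenol on 3,5-dibromo-2-fluorobenzaldehyde.
- B–O–C ether ⇐ O-phenylation of 4,5,6-tribromoguaiacol with diphenyliodonium triflate; ring B bromines ⇐ tribromination of guaiacol.
- No ring is formed; three preformed benzene rings are joined in the order B, then C, then A.

Key step: step 7

Assumption: the target is taken as the free hydrogen sulfate shown (no stereocentre); since aryl hydrogen sulfates keep best as salts, the acid form is released only in the last operation by cold cation exchange.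

**Step 1**
Reactants: 1 guaiacol (2-methoxyphenol)
Product: 2 2,3,4-tribromo-6-methoxyphenol (4,5,6-tribromoguaiacol)
Conditions: Br2 (3.1 equiv), AcOH, rt to 50 °C
Reagents that add atoms: bromine, BrBr
Why: Electrophilic aromatic bromination in which the free OH directs the first two bromines to its para and ortho carbons and the methoxy group directs the third para to itself, so that only the CH next to the methoxy carbon (meta to OH) should stay unsubstituted.

**Step 2**
Reactants: 2 2,3,4-tribromo-6-methoxyphenol; 3 diphenyliodonium triflate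
Product: 4 1,2,3-tribromo-5-methoxy-4-phenoxybenzene
Conditions: KOtBu (1.05 equiv), THF, 0 °C; then 3, 40 °C
Reagents that add atoms: none
Why: Metal-free O-arylation of a phenoxide with a diaryliodonium salt (ligand coupling on trivalent iodine), which tolerates the ortho-bromo and ortho-methoxy groups and meets no competing C–Br bond because the phenyl donor carries none.

**Step 3**
Reactants: 4 1,2,3-tribromo-5-methoxy-4-phenoxybenzene
Product: 5 3,4,5-tribromo-2-phenoxyphenol
Conditions: BBr3, CH2Cl2, −78 °C to rt; H2O quench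
Reagents that add atoms: none
Why: BBr3 demethylation of an aryl methyl ether (bromide attacks the methyl group of the O–B complex), to which the diaryl ether and the aryl bromides are inert.

**Step 4**
Reactants: 5 3,4,5-tribromo-2-phenoxyphenol; 6 3,5-dibromo-2-fluorobenzaldehyde
Product: 7 3,5-dibromo-2-(3,4,5-tribromo-2-phenoxyphenoxy)benzaldehyde
Conditions: K2CO3, dry DMAc, 100 °C
Reagents that add atoms: none
Why: Nucleophilic aromatic substitution (addition–elimination) in which the phenoxide displaces the fluoride ortho to the formyl group through a Meisenheimer adduct, while both bromines of 6 are meta to the formyl group and not activated.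

**Step 5**
Reactants: 7 3,5-dibromo-2-(3,4,5-tribromo-2-phenoxyphenoxy)benzaldehyde
Product: 9 3,5-dibromo-2-(3,4,5-tribromo-2-phenoxyphenoxy)phenol, via aryl formate 8 (not isolated)
Conditions: mCPBA, CH2Cl2, 40 °C; aq Na2SO3 wash; then MeOH, HCl (cat.), rt
Reagents that add atoms: mCPBA (3-chloroperoxybenzoic acid), OOC(=O)c1cccc(Cl)c1
Why: Baeyer–Villiger (Dakin-type) oxidation in which the aryl group of the Criegee adduct migrates to oxygen, helped by the ortho-aryloxy donor, and the resulting formate is cleaved by acid-catalysed methanolysis.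

**Step 6**
Reactants: 9 3,5-dibromo-2-(3,4,5-tribromo-2-phenoxyphenoxy)phenol
Product: 10 3,5-dibromo-2-(3,4,5-tribromo-2-phenoxyphenoxy)phenyl methanesulfonate
Conditions: MsCl, Et3N, CH2Cl2, 0 °C
Reagents that add atoms: methanesulfonyl chloride, CS(=O)(=O)Cl
Why: O-sulfonylation of a phenol, giving a mesylate that withstands Br2, FeBr3 and HBr and removes the activating effect a free OH would have on ring A.

**Step 7**
Reactants: 10 3,5-dibromo-2-(3,4,5-tribromo-2-phenoxyphenoxy)phenyl methanesulfonate
Product: 12 3,5-dibromo-2-[3,4,5-tribromo-2-(2,4-dibromophenoxy)phenoxy]phenyl methanesulfonate, via para-monobromide 11 (not isolated)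
Conditions: Br2 (2.05 equiv), FeBr3 (5 mol %), CH2Cl2, 0 °C to rt, dark
Reagents that add atoms: bromine, BrBr
Why: Electrophilic aromatic substitution: FeBr3-polarised Br2 attacks ring C to give an arenium ion stabilised by the lone pair of the ring C ether oxygen, and loss of HBr rearomatises; the first bromine should enter para (C4, giving 11) and the second ortho (C2). The closest known reaction type is the stepwise para-then-ortho bromination of diphenyl ethers with Br2 and an iron halide used to make polybrominated diphenyl ethers. No ring is closed and no stereocentre is formed. The step needs ring selectivity (ring C over rings A and B), site selectivity (C4 and C2 of ring C) and a stop after two brominations. Ring C is the only ring without bromine, the two free CH of ring A are meta to its ether oxygen and sit on a ring carrying two bromines and the sulfonate, and the single free C6–H of ring B is flanked by three deactivating bromines; the di-ortho-substituted ring B carbon also twists the B–O–C ether so that the oxygen lone pair conjugates with ring C. After C4 and C2 are filled the remaining ortho carbon C6 of ring C is meta to both new bromines and far less reactive, so 2.05 equiv of Br2 at 0 °C should stop at 12.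

**Step 8**
Reactants: 12 3,5-dibromo-2-[3,4,5-tribromo-2-(2,4-dibromophenoxy)phenoxy]phenyl methanesulfonate
Product: 13 3,5-dibromo-2-[3,4,5-tribromo-2-(2,4-dibromophenoxy)phenoxy]phenol (bromoiesol A)
Conditions: NaOH (aq), 1,4-dioxane, 60 °C; then aq HCl
Reagents that add atoms: none
Why: Hydroxide cleavage of an aryl mesylate at the S–O bond (sulfene or attack at sulfur) with the electron-poor aryloxide as leaving group; the alcohol-free medium avoids forming methyl mesylate, and the unactivated aryl bromides are not displaced.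

**Step 9**
Reactants: 13 3,5-dibromo-2-[3,4,5-tribromo-2-(2,4-dibromophenoxy)phenoxy]phenol
Product: 15 3,5-dibromo-2-[3,4,5-tribromo-2-(2,4-dibromophenoxy)phenoxy]phenyl hydrogen sulfate (bromoiesol A sulfate), via pyridinium aryl sulfate 14 (not isolated)
Conditions: SO3·pyridine, pyridine, 60 °C; then strong-acid cation-exchange resin (H+ form), MeOH/H2O, 0 °C
Reagents that add atoms: sulfur trioxide pyridine complex, O=S(=O)([O-])[n+]1ccccc1
Why: O-sulfation of a phenol by sulfur trioxide transfer from its pyridine adduct gives the pyridinium sulfate monoester, and cold cation exchange replaces pyridinium by a proton without hydrolysing the S–O–aryl bond.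

**Compound list**

1 | guaiacol (2-methoxyphenol) | COc1ccccc1O | starting material
2 | 2,3,4-tribromo-6-methoxyphenol | COc1cc(Br)c(Br)c(Br)c1O | intermediate
3 | diphenyliodonium triflate | [O-]S(=O)(=O)C(F)(F)F.c1ccc(cc1)[I+]c1ccccc1 | starting material
4 | 1,2,3-tribromo-5-methoxy-4-phenoxybenzene | COc1cc(Br)c(Br)c(Br)c1Oc1ccccc1 | intermediate
5 | 3,4,5-tribromo-2-phenoxyphenol | Oc1cc(Br)c(Br)c(Br)c1Oc1ccccc1 | intermediate
6 | 3,5-dibromo-2-fluorobenzaldehyde | O=Cc1cc(Br)cc(Br)c1F | starting material
7 | 3,5-dibromo-2-(3,4,5-tribromo-2-phenoxyphenoxy)benzaldehyde | O=Cc1cc(Br)cc(Br)c1Oc1cc(Br)c(Br)c(Br)c1Oc1ccccc1 | intermediate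
8 | 3,5-dibromo-2-(3,4,5-tribromo-2-phenoxyphenoxy)phenyl formate | O=COc1cc(Br)cc(Br)c1Oc1cc(Br)c(Br)c(Br)c1Oc1ccccc1 | intermediate
9 | 3,5-dibromo-2-(3,4,5-tribromo-2-phenoxyphenoxy)phenol | Oc1cc(Br)cc(Br)c1Oc1cc(Br)c(Br)c(Br)c1Oc1ccccc1 | intermediate
10 | 3,5-dibromo-2-(3,4,5-tribromo-2-phenoxyphenoxy)phenyl methanesulfonate | CS(=O)(=O)Oc1cc(Br)cc(Br)c1Oc1cc(Br)c(Br)c(Br)c1Oc1ccccc1 | intermediate
11 | 3,5-dibromo-2-[3,4,5-tribromo-2-(4-bromophenoxy)phenoxy]phenyl methanesulfonate | CS(=O)(=O)Oc1cc(Br)cc(Br)c1Oc1cc(Br)c(Br)c(Br)c1Oc1ccc(Br)cc1 | intermediate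
12 | 3,5-dibromo-2-[3,4,5-tribromo-2-(2,4-dibromophenoxy)phenoxy]phenyl methanesulfonate | CS(=O)(=O)Oc1cc(Br)cc(Br)c1Oc1cc(Br)c(Br)c(Br)c1Oc1ccc(Br)cc1Br | intermediate
13 | 3,5-dibromo-2-[3,4,5-tribromo-2-(2,4-dibromophenoxy)phenoxy]phenol (bromoiesol A) | Oc1cc(Br)cc(Br)c1Oc1cc(Br)c(Br)c(Br)c1Oc1ccc(Br)cc1Br | intermediate
14 | pyridinium 3,5-dibromo-2-[3,4,5-tribromo-2-(2,4-dibromophenoxy)phenoxy]phenyl sulfate | [O-]S(=O)(=O)Oc1cc(Br)cc(Br)c1Oc1cc(Br)c(Br)c(Br)c1Oc1ccc(Br)cc1Br.c1cc[nH+]cc1 | intermediate
15 | 3,5-dibromo-2-[3,4,5-tribromo-2-(2,4-dibromophenoxy)phenoxy]phenyl hydrogen sulfate (bromoiesol A sulfate) | O=S(=O)(O)Oc1cc(Br)cc(Br)c1Oc1cc(Br)c(Br)c(Br)c1Oc1ccc(Br)cc1Br | target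

**Step count:** 9 steps in total; longest linear sequence 9 steps (from guaiacol 1).

**Steps most likely to fail**

1. Step 7 (dibromination of ring C). Stoichiometric control may be lost: the reaction may halt in part at the para-monobromide stage, or run on to the second ortho carbon of ring C or to C6 of ring B, giving polybromides that separate poorly. The fallback sets out from 2 and comes back at 13, bringing ring C in with both bromines already in place.
   - Commercial 2,4-dibromo-1-iodobenzene is oxidised with mCPBA and TsOH·H2O in MeCN and trapped with 1,3,5-trimethoxybenzene to give (2,4-dibromophenyl)(2,4,6-trimethoxyphenyl)iodonium tosylate F1.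
   - F1 arylates the potassium salt of 2 (KOtBu, toluene, 50 °C), the trimethoxyphenyl group staying on iodine, to give 1,2,3-tribromo-4-(2,4-dibromophenoxy)-5-methoxybenzene F2.
   - BBr3 demethylation gives 3,4,5-tribromo-2-(2,4-dibromophenoxy)phenol F3.
   - SNAr on 6 (K2CO3, DMAc, 100 °C) gives 3,5-dibromo-2-[3,4,5-tribromo-2-(2,4-dibromophenoxy)phenoxy]benzaldehyde F4.
   - Baeyer–Villiger oxidation with mCPBA gives 3,5-dibromo-2-[3,4,5-tribromo-2-(2,4-dibromophenoxy)phenoxy]phenyl formate F5, which is methanolysed (MeOH, cat. HCl) to 13.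
   - The mesylate steps 6 and 8 are then not needed, and step 9 follows as written.

2. Step 5 (Baeyer–Villiger oxidation). On the electron-poor ring A, hydride migration in the Criegee adduct may compete with aryl migration and lead to the carboxylic acid, and peracid addition to the hindered aldehyde may be slow. The fallback sets out from 7 and comes back at 9, replacing the aldehyde by a methyl ketone so that only aryl or methyl can migrate.
   - MeMgBr (THF, −78 °C) adds to 7 to give racemic 1-[3,5-dibromo-2-(3,4,5-tribromo-2-phenoxyphenoxy)phenyl]ethanol F6.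
   - Dess–Martin periodinane oxidises it to 1-[3,5-dibromo-2-(3,4,5-tribromo-2-phenoxyphenoxy)phenyl]ethanone F7.
   - mCPBA with catalytic CF3CO2H in CH2Cl2 should give, by the preferred aryl migration, 3,5-dibromo-2-(3,4,5-tribromo-2-phenoxyphenoxy)phenyl acetate F8.
   - Methanolysis (MeOH, cat. HCl) releases 9.

3. Step 9 (sulfation). The hindered, weakly nucleophilic phenol may be sulfated incompletely, and the sulfate may hydrolyse during acidification and concentration of the free acid. The fallback sets out from 13 and comes back at 15, passing through a protected sulfate diester that can be chromatographed.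
   - The sodium phenoxide of 13 (NaH, THF, 0 °C) is treated with commercial neopentyl chlorosulfate to give neopentyl 3,5-dibromo-2-[3,4,5-tribromo-2-(2,4-dibromophenoxy)phenoxy]phenyl sulfate F9.
   - NaN3 in DMF at 70 °C removes the neopentyl group by substitution at its CH2 to give sodium 3,5-dibromo-2-[3,4,5-tribromo-2-(2,4-dibromophenoxy)phenoxy]phenyl sulfate F10, purified as the salt.
   - Cold cation exchange (H+ form) as in step 9 converts F10 to 15.

**Further compounds**

F1 | step 7 | (2,4-dibromophenyl)(2,4,6-trimethoxyphenyl)iodonium tosylate | COc1cc(OC)c([I+]c2ccc(Br)cc2Br)c(OC)c1.Cc1ccc(cc1)S(=O)(=O)[O-]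
F2 | step 7 | 1,2,3-tribromo-4-(2,4-dibromophenoxy)-5-methoxybenzene | COc1cc(Br)c(Br)c(Br)c1Oc1ccc(Br)cc1Br
F3 | step 7 | 3,4,5-tribromo-2-(2,4-dibromophenoxy)phenol | Oc1cc(Br)c(Br)c(Br)c1Oc1ccc(Br)cc1Br
F4 | step 7 | 3,5-dibromo-2-[3,4,5-tribromo-2-(2,4-dibromophenoxy)phenoxy]benzaldehyde | O=Cc1cc(Br)cc(Br)c1Oc1cc(Br)c(Br)c(Br)c1Oc1ccc(Br)cc1Br
F5 | step 7 | 3,5-dibromo-2-[3,4,5-tribromo-2-(2,4-dibromophenoxy)phenoxy]phenyl formate | O=COc1cc(Br)cc(Br)c1Oc1cc(Br)c(Br)c(Br)c1Oc1ccc(Br)cc1Br
F6 | step 5 | racemic 1-[3,5-dibromo-2-(3,4,5-tribromo-2-phenoxyphenoxy)phenyl]ethanol | CC(O)c1cc(Br)cc(Br)c1Oc1cc(Br)c(Br)c(Br)c1Oc1ccccc1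
F7 | step 5 | 1-[3,5-dibromo-2-(3,4,5-tribromo-2-phenoxyphenoxy)phenyl]ethanone | CC(=O)c1cc(Br)cc(Br)c1Oc1cc(Br)c(Br)c(Br)c1Oc1ccccc1
F8 | step 5 | 3,5-dibromo-2-(3,4,5-tribromo-2-phenoxyphenoxy)phenyl acetate | CC(=O)Oc1cc(Br)cc(Br)c1Oc1cc(Br)c(Br)c(Br)c1Oc1ccccc1
F9 | step 9 | neopentyl 3,5-dibromo-2-[3,4,5-tribromo-2-(2,4-dibromophenoxy)phenoxy]phenyl sulfate | CC(C)(C)COS(=O)(=O)Oc1cc(Br)cc(Br)c1Oc1cc(Br)c(Br)c(Br)c1Oc1ccc(Br)cc1Br
F10 | step 9 | sodium 3,5-dibromo-2-[3,4,5-tribromo-2-(2,4-dibromophenoxy)phenoxy]phenyl sulfate | [Na+].[O-]S(=O)(=O)Oc1cc(Br)cc(Br)c1Oc1cc(Br)c(Br)c(Br)c1Oc1ccc(Br)cc1Br
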